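Over time the earlier flasks show free monomer entering chains; south-east and west are stopped at 4.0 min.

| flask | free monomer | initiator | remark | time |
|---|---|---|---|---|
| theta | 0.23 M | 4.4 mM | run made earlier |  |
| epsilon | 0.34 M | 4.4 mM | run made earlier |  |
| eta | 0.65 M | 4.4 mM | run made earlier |  |
| south-east | 0.67 M | 4.4 mM |  | 4.0 min |
| west | 0.20 M | 4.4 mM |  | 4.0 min |

- theta (time / min: monomer in chains / %): 0.333: 2.2; 1.00: 8.9; 2.00: 16.7; 3.00: 23.6
- epsilon (time / min: monomer in chains / %): 0.667: 7.7; 1.33: 15.9; 2.00: 22.7; 3.00: 32.3
- eta (time / min: monomer in chains / %): 0.333: 4.3; 1.00: 15.9; 2.00: 31.4; 3.00: 42.7

(readings scatter by 0.5 percentage points)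

- the average divides the monomer in chains by the number of chains begun, living and dead together
- the numbers in the tables scatter by 0.5 percentage points (one standard deviation)
- steps that have been proposed: free monomer + initiator -> living end + monomer in chains; free monomer + living end -> monomer in chains + living end; monomer in chains + living end -> free monomer + living end; 2 initiator -> spent initiator; free monomer -> uncatalysed product
- the earlier runs do not show the number of chains; that part of a forecast is a guess

- which of the two ends with the longer chains by the average number of monomer units in a chain (chains begun, living or dead) ("neither" if they lie within 10%) (south-east / west / neither)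
- average number of monomer units in a chain (chains begun, living or dead) at the end, south-east
- average number of monomer units in a chain (chains begun, living or dead) at the end, west

Between 1.00 min and 3.00 min the theta run puts 0.0169 M min⁻¹ into chains at a mean free monomer M of 0.193 M; over the same times the eta run gives 0.0871 M min⁻¹ at 0.460 M. If living ends both add and return monomer, the net rate is G(M − Mc), where G is a rate per minute set by the living ends. These readings give G = 0.263 min⁻¹ and Mc = 0.128 M, the ceiling concentration (equilibrium monomer concentration) towards which free monomer falls. With the initiator charge held equal, the charge of free monomer and Mc are the two amounts that matter: their ratio is 5.22 in south-east and 1.56 in west. The epsilon run, not used in the line, reads 0.0359 M min⁻¹ against 0.0378 M min⁻¹ reckoned, so the same G also serves the epsilon run. Guessing one chain per initiator charged, my own reckoning gives lengths of 80.1 in south-east and 10.6 in west.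

The forecast also names south-east as longer but differs in the lengths, 320 and 115, on the reading that “the live-end count seems to depend on monomer”.

The flask gives south-east, with 84.2 there and 13.5 in west.

    free monomer + initiator → living end + monomer in chains (k = 0.147 M⁻¹ s⁻¹)
    free monomer + living end → monomer in chains + living end, rate k2*[living end]*[free monomer] (k = 1.03 M⁻¹ s⁻¹)
    monomer in chains + living end → free monomer + living end, rate k3*[living end] as long as [monomer in chains] is above zero (k = 0.115 s⁻¹)
    2 initiator → spent initiator (k = 1.45 M⁻¹ s⁻¹)
    free monomer → uncatalysed product (k = 4.77 × 10⁻⁵ s⁻¹)

South-east holds 0.00414 M of living end at 4.0 min, against the forecast's 1.08 mM of chains, and after 40.0 min its free monomer stands at 16.5% of charge, near the 19.2% that Mc gives. The difference in free monomer charged is the main reason for west's short chains: west given the charge of south-east reaches 84.2 instead of 13.5. A neighbour charged with 1.1 M reckons to 144 by the same G and Mc, and stands at 149.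

The data were computed with made-up constants, and the scatter is random.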